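The data are simulated from invented constants, and the scatter is random.

The question is how much target stands in the flask at its final time, and whether anything has stopped it by then.

the same everywhere: starting material 0.20 M; precatalyst 0.20 mM

|  | second substrate | remark | time |
|---|---|---|---|
| ash | 0.20 M (fed, over 3.0 h) | run made earlier |  |
| maple | 0.30 M (fed, over 3.0 h) | run made earlier |  |
| flask | 0.400 M (fed, over 3.0 h) |  | 10 h |

| run | time / h | target / % |
|---|---|---|
| ash | 2.00 | 6.7 |
| ash | 4.00 | 20.4 |
| ash | 6.00 | 35.9 |
| ash | 8.00 | 51.9 |
| ash | 10.0 | 64.9 |
| maple | 2.00 | 6.6 |
| maple | 4.00 | 17.9 |
| maple | 6.00 | 31.9 |
| maple | 8.00 | 46.5 |
| maple | 10.0 | 59.5 |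

(scatter of a reading: 0.3 percentage points)

1. at 10 h, what has stopped the reaction, if anything has (no working catalyst is left / all of the starting material has reacted / it is still moving / forward and back rates have come level)
2. how much target there is at 10 h, in percent of the starting material charged

- the analysis behind the earlier runs scatters by 0.3 percentage points, standard deviation
- the reaction counts as stopped when no species that holds the starting material changes by six tenths of a point or more over the second half of the time

Ash and maple differ in their charge of second substrate, while the other charges are equal. Both are still climbing at the end, by 13 percentage points and 13 points over the last interval. To compare them, treat the starting material as pseudo-first-order and take the exposure, the logarithm of charged over unconverted starting material. At 10 h it reads 1.05 for ash and 0.904 for maple.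

Two colleagues now part. The first holds that second substrate competes for the catalyst as an inhibitor competes for an enzyme, so that exposure goes as one over the charge plus a fixed amount. The two runs give that amount, the inhibition charge, 0.432 M, a reading that carries the scatter of both points. For the flask this gives an exposure of 0.795, so 54.9 % of target.

The second colleague draws a straight line: exposure falls by equal steps for equal additions of charge. Between the charges of ash and maple she is as good as he is, since both curves pass through the same two points. Beyond maple they part, and her line reaches 0.761, so 53.3 %, which is lower than his figure.

The forecast stands on his side with its own factor, saying 54.5 % and "it is still moving", on the ground that “excess second substrate mildly inhibits”. My reckoning above is a separate one and gives 54.9 %, not its number.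

The flask gives 55.3 %, and it is still moving.

    precatalyst → free catalyst (k = 0.190 h⁻¹)
    catalyst intermediate B → free catalyst + second product (k = 273 h⁻¹)
    starting material + free catalyst ⇌ catalyst intermediate A (K = 90.0 L mol⁻¹, k = 1360 L mol⁻¹ h⁻¹)
    second substrate + free catalyst ⇌ catalyst intermediate B (K = 4.77 L mol⁻¹, k = 1550 L mol⁻¹ h⁻¹)
    catalyst intermediate A → free catalyst + target (k = 3850 h⁻¹)

At 10.0 h catalyst intermediate B holds 34.3 % of the catalyst, against 1.55 % in catalyst intermediate A. The computed target stands above both reckonings, and its exposure of 0.805 lies beside the 0.795 that the inhibition charge gave. On the neighbour with 0.68 M of second substrate, the inhibition charge gives an exposure of 0.595, so 44.8 % of target. The computed result there is 45.2 %.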